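The numbers in the tables are simulated for substances that don't exist; scatter was added.

- The eta and beta runs, both at 25 °C, show right-handed product growing while left-handed substrate falls. Both substrates pass through one catalyst and one partner, so I treat them as two decays on a common clock and work with the fractions left.

| setting | epsilon | eta | gamma | beta | grey | teal | blue | red |
|---|---|---|---|---|---|---|---|---|
| left-handed substrate | 0.050 M | 0.025 M | 0.10 M | 0.050 M | 0.050 M | 0.050 M | 0.050 M | 0.050 M |
| right-handed substrate | 0.050 M | 0.025 M | 0.10 M | 0.050 M | 0.050 M | 0.050 M | 0.050 M | 0.050 M |
| partner | 0.10 M | 0.10 M | 0.10 M | 0.15 M | 0.100 M (fed, over 1.5 min) | 0.100 M | 0.100 M | 0.100 M (fed, over 1.5 min) |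
| free catalyst | 0.25 mM | 0.25 mM | 0.25 mM | 0.25 mM | 0.25 mM | 0.25 mM | 0.25 mM | 0.25 mM |
| temperature | 10 °C | 25 °C | 10 °C | 25 °C |  | 25 °C |  | 25 °C |
| remark | run made earlier | run made earlier | run made earlier | run made earlier | the addition at −5 °C, then warmed to 25 °C; the feed brings no volume worth counting | everything together at the start | everything together at the start at −5 °C, warmed to 25 °C at 1.5 min | all else is in the flask from the start; the feed brings no volume worth counting |
| time |  |  |  |  | 2.0 min | 2.0 min | 2.0 min | 2.0 min |

epsilon run (percent of the left-handed substrate and right-handed substrate together charged)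

| time / min | right-handed product / % | left-handed product / % |
|---|---|---|
| 0.500 | 0.6 | 23.7 |
| 1.00 | 1.1 | 37.3 |
| 1.33 | 2.6 | 42.3 |
| 2.00 | 5.9 | 48.4 |
| 3.00 | 10.1 | 50.9 |

eta run (percent of the left-handed substrate and right-handed substrate together charged)

| time / s | right-handed product / % | left-handed product / % |
|---|---|---|
| 20.0 | 4.4 | 33.2 |
| 40.0 | 8.1 | 44.3 |
| 60.0 | 14.0 | 49.4 |
| 80.0 | 19.9 | 50.4 |
| 90.0 | 21.2 | 49.9 |

gamma run (percent of the left-handed substrate and right-handed substrate together charged)

| time / min | right-handed product / % | left-handed product / % |
|---|---|---|
| 0.333 | 0 | 10.0 |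
| 0.500 | 1.0 | 11.6 |
| 0.833 | 0 | 19.3 |
| 2.00 | 1.9 | 31.6 |
| 3.00 | 2.4 | 36.7 |

beta run (percent of the left-handed substrate and right-handed substrate together charged)

| time / s | right-handed product / % | left-handed product / % |
|---|---|---|
| 20.0 | 5.5 | 33.2 |
| 40.0 | 7.1 | 46.0 |
| 60.0 | 14.4 | 48.3 |
| 80.0 | 16.4 | 51.4 |
| 90.0 | 22.0 | 49.8 |

(each reading ± 1 percentage point)

- the flask that comes out highest in amount of right-handed product, in percent of the left-handed substrate and right-handed substrate together charged; "all alike" if 1.5 percentage points covers them all (grey / teal / blue / red / all alike)
- amount of right-handed product at the end, in percent of the left-handed substrate and right-handed substrate together charged, grey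
- amount of right-handed product at the end, in percent of the left-handed substrate and right-handed substrate together charged, teal
- amount of right-handed product at the end, in percent of the left-handed substrate and right-handed substrate together charged, blue
- amount of right-handed product at the end, in percent of the left-handed substrate and right-handed substrate together charged, red

- free catalyst is single-handed; left-handed substrate and right-handed substrate are mirror images of each other, charged as a racemate, each of them at the stated concentration
- steps thought possible: free catalyst + left-handed substrate <-> catalyst intermediate A; free catalyst + right-handed substrate <-> catalyst intermediate B; partner + catalyst intermediate A -> free catalyst + left-handed product; partner + catalyst intermediate B -> free catalyst + right-handed product; partner -> decomposition product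

- Pooling the readings at 20.0 s and 40.0 s, the eta run gives a ratio of decays of 12.1 and the beta run 13.4, though their charges differ.
- Their mean, s = 12.8, is my selectivity factor: the natural log of the fraction of left-handed substrate left, over the same log for right-handed substrate. It is a ratio of two time constants, with time and partner folded out.
- So at 25 °C, with the two substrates charged equal, I take the fraction of right-handed substrate left as the left-handed fraction raised to the power of one over s, and right-handed product, in percent of both together, as 0.5 times the fraction of right-handed substrate lost. Red and teal, both at 25 °C, should share this curve. Red's partner comes in over 1.5 min and teal's stands there from the start, so I place red behind teal on it.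
- The epsilon run at 10 °C reads 29.7, higher than s, so I expect blue and grey, cold for 1.5 min, below red and teal.
- One number ranks but does not date. The epsilon run has teal's charges but is colder; its left-handed fraction at 2.00 min, 3.20%, a scattered reading, placed on this curve gives 11.8%, my rough estimate for teal.
- The forecast names teal: grey 5.5%, teal 17%, blue 6.5%, red 11.5%, with growth “mainly at 25 °C and after the left-handed substrate is spent”. Its teal stands above my estimate.
- Teal gives 14.7%, red 9.26%, blue 4.95%, grey 4.48%, so teal is highest and the forecast held. At 2.00 min teal keeps 2.2% of its left-handed substrate, unbound, and s turns that into 12.9%, lower than the flask.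

    free catalyst + left-handed substrate ⇌ catalyst intermediate A (K = 51.0 M⁻¹, k = 79000 M⁻¹ s⁻¹, Ea = 12.0 kJ mol⁻¹, ΔH = −51.0 kJ mol⁻¹)
    free catalyst + right-handed substrate ⇌ catalyst intermediate B (K = 13.0 M⁻¹, k = 3500 M⁻¹ s⁻¹, Ea = 23.0 kJ mol⁻¹, ΔH = −19.0 kJ mol⁻¹)
    partner + catalyst intermediate A → free catalyst + left-handed product (k = 100 M⁻¹ s⁻¹, Ea = 36.0 kJ mol⁻¹)
    partner + catalyst intermediate B → free catalyst + right-handed product (k = 36.0 M⁻¹ s⁻¹, Ea = 51.0 kJ mol⁻¹)
    partner → decomposition product (k = 3.80 × 10⁻⁵ s⁻¹, Ea = 102 kJ mol⁻¹)
    (constants at 25 °C)

- In the neighbour like teal but with 0.060 M of partner, 21% of the left-handed substrate stays unbound, and s gives 5.70%. The computed flask gives 6.59%.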